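# Synthesis design for CNP0280662.1: late-stage reductive hydroxymethylation of a core-bound but-2-ynoate

Atom labels used throughout: C1 is the benzylic carbinol carbon, C2 the adjacent stereocentre and C3 the oxymethylene carbon. C4–C6 is the cinnamyl arm, with C5=C6 the E alkene and C6 bearing the 4-methoxyphenyl ring. C1'–C4' is the acyl unit (C1' carbonyl, C2'=C3' alkene, C4' methyl, hydroxymethyl on C2'). O1 and O3 are the oxygens on C1 and C3.

## The problem

The target is an acyclic 1,3-dioxygenated three-carbon core: C1 is a secondary benzylic carbinol carrying the 3,4-dimethoxyphenyl ring, C2 bears the C3 oxymethylene and the (E)-3-(4-methoxyphenyl)prop-2-enyl arm C4–C6, and the primary oxygen O3 is acylated by a (Z)-2-(hydroxymethyl)but-2-enoyl unit. No ring other than the two arenes is present, so stereochemical information can only be passed along the open chain. The two stereocentres, C1 (S) and C2 (R), are adjacent and syn in the aldol sense; because C2 carries two methylene groups of similar size (C3 and C4), neither centre can be relied on to control the other by 1,2-induction, and they are best set together when the C1–C2 bond is formed. O1 and O3 must be told apart because only O3 is acylated, and a free O1 next to the O3 ester invites 1,3-acyl migration under base. The C1–O bond is benzylic and para to a methoxy group, so it ionises under acid, and the electron-rich styrene rules out hydrogenation, strong oxidants and strong Lewis acids. The C2'=C3' alkene has the C4' methyl cis to the carbonyl, the less stable angelate-type geometry, which is easily lost under base, nucleophilic catalysis or carboxyl activation of the corresponding acid. The enabling feature is that C3' carries H and methyl while C2' carries the hydroxymethyl carbon cis to that hydrogen, which is the formal syn addition of H and CH2OH across C2'≡C3' of a but-2-ynoate. The acyl unit can therefore be attached as a geometry-free alkynoate and its alkene created afterwards on the intact ester.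

## Retrosynthesis

**O1–Si bond.** Target 16 is traced back to its O1 triethylsilyl ether 15. O1 has to be masked during the hydride chemistry that precedes it. A triethylsilyl group is chosen because buffered HF·pyridine removes it without the base that would move the acyl group and without acid strong enough to ionise C1. The forward step must only spare the Z enoate and the allylic alcohol.

**C2'–CH2OH and C3'–H bonds.** Silyl ether 15 is disconnected to the but-2-ynoate 12 and formaldehyde 13. The neighbouring cut is the O3–C1' ester bond to an acyl donor that already carries the Z alkene. That route would need a separate stereodefined synthesis of the donor, protection of its hydroxyl, and carboxyl activation of an angelate-type acid, which is where such acids isomerise. Making the alkene on the intact ester avoids all three. The precursor 12 lacks the alkene geometry, the hydroxymethyl group and any protecting group on the acyl unit. The forward reaction must deliver hydride to C3' in conjugate fashion and capture the resulting allenolate 14 at C2' with formaldehyde on the hydrogen side.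

**O3–C1' bond.** Ynoate 12 comes from primary alcohol 10 and but-2-ynoic acid 11. The acid is commercial, unhindered and has neither alkene geometry nor α-hydrogens. The forward esterification only has to avoid nucleophile-induced decomposition of the ynoate. It meets a single free hydroxyl, because O1 is already silylated.

**C3 oxidation level and O1 protection.** Alcohol 10 is derived from the silylated aldol imide 9 by reductive removal of the auxiliary, and 9 from the aldol adduct 8 by silylation. Silylating O1 while C3 is still at the carboxyl level differentiates the two oxygens without any selective reaction. It also blocks retro-aldol during reduction. The forward reduction must attack the exocyclic imide carbonyl and leave the styrene alone, which points to LiBH4, not to hydrogenation or borane.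

**C1–C2 bond.** Adduct 8 is cut into imide 5 and 3,4-dimethoxybenzaldehyde 6. This is the one step that creates both stereocentres at once. A boron-mediated auxiliary aldol is preferred over catalytic reduction of a racemic α-branched aryl ketone under dynamic kinetic resolution. The syn selectivity of such reductions for a plain α-alkyl branch is less dependable than the closed transition state of the Z boron enolate 7. The price is one extra step and a stoichiometric but recoverable auxiliary.

**C5=C6 and N–acyl bonds.** Imide 5 is cut at the styrene double bond into the pent-4-enoyl imide 3 and 4-methoxystyrene 4. Imide 3 comes from (S)-4-benzyloxazolidin-2-one 1 and pent-4-enoyl chloride 2. All four are commercial or one step from commercial materials. The metathesis only has to give the conjugated E alkene, which is the thermodynamic outcome.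

## Roads not taken

Alternative 1: Ireland–Claisen rearrangement with chirality transfer. The cut is the C2–C4 bond. In the forward step the allylic ester (S)-1-(4-methoxyphenyl)prop-2-en-1-yl 3-[(tert-butyldimethylsilyl)oxy]propanoate A1 would be converted with LiN(i-Pr)2 and Me3SiCl in THF into its silyl ketene acetal. A chair-like [3,3] shift then forms C2–C4, breaks C6–O and gives (R,E)-2-{[(tert-butyldimethylsilyl)oxy]methyl}-5-(4-methoxyphenyl)pent-4-enoic acid A2.
- Merits: C2 and the E styrene arise in one metal-free step from A1. The equatorial aryl group fixes the alkene geometry intrinsically. On this point the road is better than the cross-metathesis of the chosen plan, which needs an excess of 4 and the second-generation Grubbs catalyst.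
- Weak points:
  - The configuration at C2 of A2 is only as good as the ketene acetal geometry. For a β-silyloxy ester such as A1 this is blurred by possible lithium chelation, and enolisation competes with β-elimination of silanolate.
  - The C6–O bond of A1 is benzylic, allylic and para to methoxy. Ionisation threatens racemisation and 1,3-transposition, and the enantiopure carbinol needs its own asymmetric step.
  - Acid A2 holds only C2. C1 would have to be made later by adding an aryl nucleophile to a C2-branched carbonyl, under 1,2-induction from a centre with two similar methylene substituents.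
- Comparison: the chosen plan sets C1 and C2 together under reagent control and never depends on an ionisable stereocentre. The road through A2 also says nothing about the Z acyl unit and would need the same endgame after more steps.

Alternative 2: scandium-catalysed asymmetric hydroxymethylation. The cut is the C2–C3 bond. In the forward step the Z silyl enol ether trimethyl{[(1Z,4E)-1-(3,4-dimethoxyphenyl)-5-(4-methoxyphenyl)penta-1,4-dien-1-yl]oxy}silane A3 would react with aqueous formaldehyde 13 under Sc(OTf)3 and a chiral 2,2'-bipyridine diol ligand. The product would be (R,E)-1-(3,4-dimethoxyphenyl)-2-(hydroxymethyl)-5-(4-methoxyphenyl)pent-4-en-1-one A4.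
- Merits: the road from A3 to A4 is catalytic in the chiral element, needs no auxiliary and is probably shorter. It also delivers O3 free while C1 is still a ketone, so O1 and O3 are differentiated with no protecting group. In these respects it is better than the chosen plan.
- Weak points:
  - The only stereocentre of A4 lies α to an aryl ketone and β to a hydroxyl. It can epimerise, lose formaldehyde by retro-aldol, or dehydrate to the α-methylene ketone.
  - High selectivity in this reaction type is established mainly for small α-substituents. It also requires enol ether A3 as a geometrically pure Z isomer.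
  - C1 must then be created by reduction of the ketone of A4 with syn 1,2-induction, which the two similar C2 substituents do not secure.
- Comparison: the chosen plan answers with one closed-transition-state aldol that fixes both centres, and with a C2 that is never adjacent to a ketone after that step. The cost is a stoichiometric auxiliary and two extra operations.

Alternative 3: hydroboration and B-alkyl Suzuki coupling at a methylene. The cut is the C4–C5 bond together with C2–H. In the forward step 9-borabicyclo[3.3.1]nonane would add to the 1,1-disubstituted alkene of (R)-1-(3,4-dimethoxyphenyl)-2-methylidenepropane-1,3-diol bis(tert-butyldimethylsilyl) ether A5, boron going to C4 and hydrogen to C2. The C4–B bond would then be coupled in the same flask with (E)-1-(2-bromoethenyl)-4-methoxybenzene A6 under PdCl2(dppf) (divalent palladium, reduced in the flask to zerovalent palladium) and aqueous base. The product is (1S,2R)-1-(3,4-dimethoxyphenyl)-2-[(E)-3-(4-methoxyphenyl)prop-2-enyl]propane-1,3-diol bis(tert-butyldimethylsilyl) ether A7.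
- Merits: the road is convergent. The E styrene is carried in intact from bromide A6 with retention, which is more secure than metathesis. The arm could be varied late.
- Weak points:
  - C2 is set by 1,2-induction from C1 of A5 through allylic strain. The usual sense for 9-borabicyclo[3.3.1]nonane is the one required, but the model is secure for a small alkene substituent. Here the substituent is a silyloxymethyl group of real size, so the level of selectivity is open.
  - Enantiopure A5 needs an asymmetric Morita–Baylis–Hillman reaction of aldehyde 6 or a resolution.
  - In A7 both oxygens carry the same silyl group. A selective primary desilylation is needed, and later a slower cleavage of a benzylic tert-butyldimethylsilyl ether beside the sensitive acyl unit.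
- Comparison: the chosen plan offers reagent-controlled creation of both centres and built-in O1/O3 differentiation. It concedes that its styrene geometry rests on thermodynamic control in a metathesis, where the coupling of A6 would be stereospecific.

Key step: step 7

Assumption: formaldehyde 13 is used as the anhydrous monomer in THF, freshly made by thermal cracking of commercial paraformaldehyde.

## Route

Step 1
Reactants: 1 (S)-4-benzyloxazolidin-2-one; 2 pent-4-enoyl chloride
Product: 3 (S)-4-benzyl-3-(pent-4-enoyl)oxazolidin-2-one
Conditions: Et3N, DMAP (cat.), CH2Cl2, 0 °C → rt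
Reagents that add atoms: none
Why: N-acylation of the oxazolidinone by the acid chloride under nucleophilic catalysis by DMAP; the auxiliary stereocentre is not involved.

Step 2
Reactants: 3 (S)-4-benzyl-3-(pent-4-enoyl)oxazolidin-2-one; 4 4-methoxystyrene (1-ethenyl-4-methoxybenzene)
Product: 5 (S)-4-benzyl-3-[(E)-5-(4-methoxyphenyl)pent-4-enoyl]oxazolidin-2-one
Conditions: second-generation Grubbs catalyst RuCl2(=CHPh)(PCy3)(H2IMes) (cat.), 4 (excess), CH2Cl2, 40 °C
Reagents that add atoms: none
Why: Olefin cross-metathesis of a terminal alkene with a styrene, driven by loss of ethylene; the conjugated 1,2-disubstituted alkene should form as the E isomer under thermodynamic control, and any homodimer of 3 can re-enter the cycle.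

Step 3
Reactants: 5 (S)-4-benzyl-3-[(E)-5-(4-methoxyphenyl)pent-4-enoyl]oxazolidin-2-one; 6 3,4-dimethoxybenzaldehyde
Product: 8 (S)-4-benzyl-3-{(2S,4E)-2-[(S)-(3,4-dimethoxyphenyl)(hydroxy)methyl]-5-(4-methoxyphenyl)pent-4-enoyl}oxazolidin-2-one, via Z dibutylboron enolate 7 (not isolated)
Conditions: n-Bu2BOTf, i-Pr2NEt, CH2Cl2, 0 °C; then 6, −78 °C → 0 °C; then pH 7 phosphate buffer, MeOH, 30% H2O2, 0 °C
Reagents that add atoms: none
Why: Evans syn aldol reaction: soft enolisation gives Z boron enolate 7, which adds to 6 through a Zimmerman–Traxler chair with the aryl group equatorial (syn), on the enolate face remote from the benzyl group of the dipole-opposed (S)-auxiliary; this sets the acyl C2 as S and the carbinol as S, which are C2 and C1 of the target.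

Step 4
Reactants: 8 (S)-4-benzyl-3-{(2S,4E)-2-[(S)-(3,4-dimethoxyphenyl)(hydroxy)methyl]-5-(4-methoxyphenyl)pent-4-enoyl}oxazolidin-2-one
Product: 9 (S)-4-benzyl-3-{(2S,4E)-2-[(S)-(3,4-dimethoxyphenyl)(triethylsilyloxy)methyl]-5-(4-methoxyphenyl)pent-4-enoyl}oxazolidin-2-one
Conditions: Et3SiCl, imidazole, DMF, 0 °C → rt
Reagents that add atoms: chlorotriethylsilane, CC[Si](Cl)(CC)CC
Why: Silylation of the secondary alcohol with a silyl chloride and imidazole; doing it while C3 is still an imide carbonyl differentiates O1 from O3 without a selective step, and the near-neutral medium avoids retro-aldol and ionisation at C1.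

Step 5
Reactants: 9 (S)-4-benzyl-3-{(2S,4E)-2-[(S)-(3,4-dimethoxyphenyl)(triethylsilyloxy)methyl]-5-(4-methoxyphenyl)pent-4-enoyl}oxazolidin-2-one
Product: 10 (2R,3S)-3-(3,4-dimethoxyphenyl)-2-[(E)-3-(4-methoxyphenyl)prop-2-enyl]-3-(triethylsilyloxy)propan-1-ol
Conditions: LiBH4, MeOH (1 equiv), THF, 0 °C
Reagents that add atoms: none
Why: Reductive cleavage of the N-acyl oxazolidinone by lithium borohydride at the lithium-activated exocyclic carbonyl, which releases auxiliary 1 for reuse and leaves the styrene and the silyl ether untouched; no stereocentre is affected, and the C2 descriptor changes from S to R only because the carbonyl carbon becomes CH2OH and drops in CIP rank.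

Step 6
Reactants: 10 (2R,3S)-3-(3,4-dimethoxyphenyl)-2-[(E)-3-(4-methoxyphenyl)prop-2-enyl]-3-(triethylsilyloxy)propan-1-ol; 11 but-2-ynoic acid
Product: 12 (2R,3S)-3-(3,4-dimethoxyphenyl)-2-[(E)-3-(4-methoxyphenyl)prop-2-enyl]-3-(triethylsilyloxy)propyl but-2-ynoate
Conditions: DCC, DMAP (cat.), CH2Cl2, −20 °C → 0 °C
Reagents that add atoms: none
Why: Steglich esterification of the only free hydroxyl; the acid has no alkene geometry and no α-hydrogen, so nothing can isomerise, and low temperature with little DMAP limits conjugate addition of the catalyst to the ynoate.

Step 7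
Reactants: 12 (2R,3S)-3-(3,4-dimethoxyphenyl)-2-[(E)-3-(4-methoxyphenyl)prop-2-enyl]-3-(triethylsilyloxy)propyl but-2-ynoate; 13 formaldehyde
Product: 15 (2R,3S)-3-(3,4-dimethoxyphenyl)-2-[(E)-3-(4-methoxyphenyl)prop-2-enyl]-3-(triethylsilyloxy)propyl (Z)-2-(hydroxymethyl)but-2-enoate, via aluminium allenolate 14 (not isolated)
Conditions: i-Bu2AlH, N-methylmorpholine N-oxide, THF, 0 °C; then 13 (monomer in THF, excess), −78 °C → 0 °C; aq. potassium sodium tartrate
Reagents that add atoms: none
Why: The N-oxide-complexed hydride is a weakly Lewis-acidic donor that adds to C3' of the ynoate in conjugate fashion and does not attack the ester carbonyl, giving aluminium allenolate 14, which is in equilibrium with its C-bound α-alumino enoate form, the product of syn H–Al addition. C2' of 14 is sp-hybridised and its nucleophilic lobe lies in the plane that contains the C3' hydrogen and methyl, so formaldehyde 13 bonds to C2' from the hydrogen side; the new CH2O carbon ends cis to H and the methyl cis to the ester carbonyl, which is the kinetic Z alkene. The closest known reaction type is the vinylalumination (reductive aldol) of alkyl alk-2-ynoates with i-Bu2AlH–Lewis base complexes and aldehydes, which gives Z-configured 2-(1-hydroxyalkyl)alk-2-enoates. No ring closes and no stereocentre is formed; C1 and C2 are spectators, and the only stereochemical element is the C2'=C3' geometry, set by the allenolate face as described. The step needs 1,4- over 1,2-hydride delivery and an untouched core: the ester is a primary alkyl ynoate like the known substrates, O1 is silylated so that no alkoxide consumes hydride or attacks the ester, and the styrene and aryl ethers are inert to the complexed hydride at 0 °C. Any Al–H left over is consumed by the excess of 13 before work-up, and the cold tartrate quench should prevent Z-to-E equilibration.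

Step 8
Reactants: 15 (2R,3S)-3-(3,4-dimethoxyphenyl)-2-[(E)-3-(4-methoxyphenyl)prop-2-enyl]-3-(triethylsilyloxy)propyl (Z)-2-(hydroxymethyl)but-2-enoate
Product: 16 (2R,3S)-3-(3,4-dimethoxyphenyl)-3-hydroxy-2-[(E)-3-(4-methoxyphenyl)prop-2-enyl]propyl (Z)-2-(hydroxymethyl)but-2-enoate (CNP0280662.1)
Conditions: HF·pyridine, pyridine, THF, 0 °C
Reagents that add atoms: none
Why: Fluoride-driven cleavage of the triethylsilyl ether; the pyridine buffer keeps the medium too weakly acidic to ionise the 4-alkoxybenzylic C1–O bond and too weakly basic for O3-to-O1 acyl migration or Z-to-E isomerisation, and the ester and primary allylic alcohol are inert.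

## Compound list

1 | (S)-4-benzyloxazolidin-2-one | O=C1N[C@@H](Cc2ccccc2)CO1 | starting material
2 | pent-4-enoyl chloride | C=CCCC(=O)Cl | starting material
3 | (S)-4-benzyl-3-(pent-4-enoyl)oxazolidin-2-one | C=CCCC(=O)N1C(=O)OC[C@@H]1Cc1ccccc1 | intermediate
4 | 4-methoxystyrene | C=Cc1ccc(OC)cc1 | starting material
5 | (S)-4-benzyl-3-[(E)-5-(4-methoxyphenyl)pent-4-enoyl]oxazolidin-2-one | COc1ccc(/C=C/CCC(=O)N2C(=O)OC[C@@H]2Cc2ccccc2)cc1 | intermediate
6 | 3,4-dimethoxybenzaldehyde | COc1ccc(C=O)cc1OC | starting material
7 | Z dibutylboron enolate of 5 (formed in the flask) | CCCCB(CCCC)O/C(=C\C/C=C/c1ccc(OC)cc1)N1C(=O)OC[C@@H]1Cc1ccccc1 | intermediate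
8 | (S)-4-benzyl-3-{(2S,4E)-2-[(S)-(3,4-dimethoxyphenyl)(hydroxy)methyl]-5-(4-methoxyphenyl)pent-4-enoyl}oxazolidin-2-one | O=C(N1C(=O)OC[C@@H]1Cc1ccccc1)[C@@H](C/C=C/c1ccc(OC)cc1)[C@H](O)c1ccc(OC)c(OC)c1 | intermediate
9 | (S)-4-benzyl-3-{(2S,4E)-2-[(S)-(3,4-dimethoxyphenyl)(triethylsilyloxy)methyl]-5-(4-methoxyphenyl)pent-4-enoyl}oxazolidin-2-one | O=C(N1C(=O)OC[C@@H]1Cc1ccccc1)[C@@H](C/C=C/c1ccc(OC)cc1)[C@H](O[Si](CC)(CC)CC)c1ccc(OC)c(OC)c1 | intermediate
10 | (2R,3S)-3-(3,4-dimethoxyphenyl)-2-[(E)-3-(4-methoxyphenyl)prop-2-enyl]-3-(triethylsilyloxy)propan-1-ol | OC[C@@H](C/C=C/c1ccc(OC)cc1)[C@H](O[Si](CC)(CC)CC)c1ccc(OC)c(OC)c1 | intermediate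
11 | but-2-ynoic acid | CC#CC(=O)O | starting material
12 | (2R,3S)-3-(3,4-dimethoxyphenyl)-2-[(E)-3-(4-methoxyphenyl)prop-2-enyl]-3-(triethylsilyloxy)propyl but-2-ynoate | CC#CC(=O)OC[C@@H](C/C=C/c1ccc(OC)cc1)[C@H](O[Si](CC)(CC)CC)c1ccc(OC)c(OC)c1 | intermediate
13 | formaldehyde | C=O | starting material
14 | diisobutylaluminium allenolate of 12, O-bound, allene axis undefined (formed in the flask) | CC=C=C(O[Al](CC(C)C)CC(C)C)OC[C@@H](C/C=C/c1ccc(OC)cc1)[C@H](O[Si](CC)(CC)CC)c1ccc(OC)c(OC)c1 | intermediate
15 | (2R,3S)-3-(3,4-dimethoxyphenyl)-2-[(E)-3-(4-methoxyphenyl)prop-2-enyl]-3-(triethylsilyloxy)propyl (Z)-2-(hydroxymethyl)but-2-enoate | C/C=C(/CO)C(=O)OC[C@@H](C/C=C/c1ccc(OC)cc1)[C@H](O[Si](CC)(CC)CC)c1ccc(OC)c(OC)c1 | intermediate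
16 | (2R,3S)-3-(3,4-dimethoxyphenyl)-3-hydroxy-2-[(E)-3-(4-methoxyphenyl)prop-2-enyl]propyl (Z)-2-(hydroxymethyl)but-2-enoate | C/C=C(/CO)C(=O)OC[C@@H](C/C=C/c1ccc(OC)cc1)[C@H](O)c1ccc(OC)c(OC)c1 | target

## Step count and risk assessment

Total step count: 8. Longest linear sequence: 8 steps, from 1 and 2 to 16.

**Step 7 (key step).** Hydride delivery to the ester carbonyl in place of C3' would cleave the acyl unit from the core. Slow capture of the allenolate by formaldehyde, which repolymerises easily, would allow protonation or equilibration, with loss of the hydroxymethyl group or of the Z geometry. The fallback sets out from 12 and returns at 15, and replaces the reductive aldol by three steps of known type that build the same alkene by tin chemistry. Syn hydrostannation of 12 with Bu3SnH and Pd(PPh3)4 (zerovalent palladium) in THF should place tin on C2' and hydrogen on C3', giving (2R,3S)-3-(3,4-dimethoxyphenyl)-2-[(E)-3-(4-methoxyphenyl)prop-2-enyl]-3-(triethylsilyloxy)propyl (E)-2-(tributylstannyl)but-2-enoate F1. Iododestannylation with I2 in CH2Cl2 at 0 °C, with retention, gives (2R,3S)-3-(3,4-dimethoxyphenyl)-2-[(E)-3-(4-methoxyphenyl)prop-2-enyl]-3-(triethylsilyloxy)propyl (E)-2-iodobut-2-enoate F2. Stille hydroxymethylation of this iodide with (tributylstannyl)methanol and Pd(PPh3)4 in dioxane forms the C2'–CH2OH bond with retention and delivers 15.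

**Step 2.** Homodimerisation of the styrene partner to the stilbene, and alkene migration along the chain by ruthenium hydride species formed from the catalyst, could erode conversion and deliver chain-shortened or positionally isomeric material. Incomplete E selectivity is a lesser risk. The fallback by-passes 3, sets out from oxazolidinone 1 and returns at 5, building the styrene by a sigmatropic shift. Vinylmagnesium bromide is added to 4-methoxybenzaldehyde to give racemic 1-(4-methoxyphenyl)prop-2-en-1-ol F3. Johnson–Claisen rearrangement with triethyl orthoacetate and catalytic propionic acid at 140 °C gives ethyl (E)-5-(4-methoxyphenyl)pent-4-enoate F4. Saponification with LiOH gives (E)-5-(4-methoxyphenyl)pent-4-enoic acid F5. This acid is activated as its pivaloyl mixed anhydride (PivCl, Et3N, THF) and joined to 1 in the presence of LiCl to give 5.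

**Step 5.** In this α-branched, β-silyloxy imide the hydride may attack the ring carbonyl. This endocyclic cleavage opens the auxiliary and does not release the alcohol. The fallback sets out from 9 and returns at 10. Lithium ethanethiolate (EtSH, n-BuLi, THF, 0 °C) attacks only the exocyclic carbonyl and gives S-ethyl (2S,4E)-2-[(S)-(3,4-dimethoxyphenyl)(triethylsilyloxy)methyl]-5-(4-methoxyphenyl)pent-4-enethioate F6 while returning auxiliary 1. The thioester is then reduced with LiBH4 in Et2O to 10.

**Step 6.** Conjugate addition of DMAP to the activated ynoate, leading to oligomerisation, and rearrangement of the activated acid to an N-acylurea would consume the acid and the valuable alcohol. The fallback sets out from 10 and returns at 12 by activating the alcohol, not the acid. A Mitsunobu esterification with 11, PPh3 and diisopropyl azodicarboxylate in THF at 0 °C has no nucleophilic amine present; the phosphine is premixed with the azodicarboxylate so that it is bound as the betaine before it meets the ynoic acid. No new compound is made (entry F0).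

**Step 8.** The final product combines a base-sensitive β-acyloxy alcohol, an isomerisable Z enoate and an ionisable benzylic carbinol. Acyl migration from O3 to O1, Z-to-E isomerisation or ionisation at C1 during desilylation would all cost material at the last step. The fallback sets out from 12 and returns at 16, moving the deprotection ahead of the key step. The silyl group is removed from the robust ynoate with buffered HF·pyridine to give (2R,3S)-3-(3,4-dimethoxyphenyl)-3-hydroxy-2-[(E)-3-(4-methoxyphenyl)prop-2-enyl]propyl but-2-ynoate F7. The reductive hydroxymethylation is then run on this hydroxy ynoate with one extra equivalent of the i-Bu2AlH–N-methylmorpholine N-oxide complex. O1 is masked in the flask as its aluminium alkoxide, and the tartrate work-up gives 16 directly.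

## Further compounds

F1 | step 7 | (2R,3S)-3-(3,4-dimethoxyphenyl)-2-[(E)-3-(4-methoxyphenyl)prop-2-enyl]-3-(triethylsilyloxy)propyl (E)-2-(tributylstannyl)but-2-enoate | C/C=C(/[Sn](CCCC)(CCCC)CCCC)C(=O)OC[C@@H](C/C=C/c1ccc(OC)cc1)[C@H](O[Si](CC)(CC)CC)c1ccc(OC)c(OC)c1
F2 | step 7 | (2R,3S)-3-(3,4-dimethoxyphenyl)-2-[(E)-3-(4-methoxyphenyl)prop-2-enyl]-3-(triethylsilyloxy)propyl (E)-2-iodobut-2-enoate | C/C=C(/I)C(=O)OC[C@@H](C/C=C/c1ccc(OC)cc1)[C@H](O[Si](CC)(CC)CC)c1ccc(OC)c(OC)c1
F3 | step 2 | 1-(4-methoxyphenyl)prop-2-en-1-ol (racemic) | C=CC(O)c1ccc(OC)cc1
F4 | step 2 | ethyl (E)-5-(4-methoxyphenyl)pent-4-enoate | CCOC(=O)CC/C=C/c1ccc(OC)cc1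
F5 | step 2 | (E)-5-(4-methoxyphenyl)pent-4-enoic acid | OC(=O)CC/C=C/c1ccc(OC)cc1
F6 | step 5 | S-ethyl (2S,4E)-2-[(S)-(3,4-dimethoxyphenyl)(triethylsilyloxy)methyl]-5-(4-methoxyphenyl)pent-4-enethioate | CCSC(=O)[C@@H](C/C=C/c1ccc(OC)cc1)[C@H](O[Si](CC)(CC)CC)c1ccc(OC)c(OC)c1
F0 | step 6 | none | none
F7 | step 8 | (2R,3S)-3-(3,4-dimethoxyphenyl)-3-hydroxy-2-[(E)-3-(4-methoxyphenyl)prop-2-enyl]propyl but-2-ynoate | CC#CC(=O)OC[C@@H](C/C=C/c1ccc(OC)cc1)[C@H](O)c1ccc(OC)c(OC)c1
A1 | alternative 1 | (S)-1-(4-methoxyphenyl)prop-2-en-1-yl 3-[(tert-butyldimethylsilyl)oxy]propanoate | C=C[C@H](OC(=O)CCO[Si](C)(C)C(C)(C)C)c1ccc(OC)cc1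
A2 | alternative 1 | (R,E)-2-{[(tert-butyldimethylsilyl)oxy]methyl}-5-(4-methoxyphenyl)pent-4-enoic acid | CC(C)(C)[Si](C)(C)OC[C@@H](C/C=C/c1ccc(OC)cc1)C(=O)O
A3 | alternative 2 | trimethyl{[(1Z,4E)-1-(3,4-dimethoxyphenyl)-5-(4-methoxyphenyl)penta-1,4-dien-1-yl]oxy}silane | C[Si](C)(C)O/C(=C\C/C=C/c1ccc(OC)cc1)c1ccc(OC)c(OC)c1
A4 | alternative 2 | (R,E)-1-(3,4-dimethoxyphenyl)-2-(hydroxymethyl)-5-(4-methoxyphenyl)pent-4-en-1-one | OC[C@@H](C/C=C/c1ccc(OC)cc1)C(=O)c1ccc(OC)c(OC)c1
A5 | alternative 3 | (R)-1-(3,4-dimethoxyphenyl)-2-methylidenepropane-1,3-diol bis(tert-butyldimethylsilyl) ether | CC(C)(C)[Si](C)(C)OCC(=C)[C@H](O[Si](C)(C)C(C)(C)C)c1ccc(OC)c(OC)c1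
A6 | alternative 3 | (E)-1-(2-bromoethenyl)-4-methoxybenzene | Br/C=C/c1ccc(OC)cc1
A7 | alternative 3 | (1S,2R)-1-(3,4-dimethoxyphenyl)-2-[(E)-3-(4-methoxyphenyl)prop-2-enyl]propane-1,3-diol bis(tert-butyldimethylsilyl) ether | CC(C)(C)[Si](C)(C)OC[C@@H](C/C=C/c1ccc(OC)cc1)[C@H](O[Si](C)(C)C(C)(C)C)c1ccc(OC)c(OC)c1
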